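The readings come from a simulation for substances that don't exist; scatter was added.

The vessel is a closed, stirred, isothermal flask. In it the enzyme turns starting material into target, and target goes on to over-reaction product. The protic impurity quenches some starting material, and the enzyme destroys itself in pairs.

| flask | starting material | protic impurity | enzyme | remark | time |
|---|---|---|---|---|---|
| winter | 41 mM | 4.1 mM | 0.37 µM | run made earlier |  |
| summer | 41 mM | 4.1 mM | 1.5 µM | run made earlier |  |
| midnight | 82 mM | 4.1 mM | 0.74 µM | run made earlier |  |
| flask | 41 mM | 4.10 mM | 0.74 µM |  | 25 h |

| run | time / h | target / % | starting material / % |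
|---|---|---|---|
| winter | 0.250 | 14.7 | 80.4 |
| winter | 1.00 | 40.8 | 42.0 |
| winter | 5.00 | 19.4 | 2.4 |
| winter | 20.0 | 0 | 0.1 |
| summer | 0.250 | 49.6 | 44.0 |
| summer | 1.00 | 67.1 | 5.7 |
| summer | 5.00 | 13.0 | 0 |
| summer | 20.0 | 0.2 | 1.3 |
| midnight | 0.250 | 19.4 | 77.0 |
| midnight | 1.00 | 51.6 | 30.7 |
| midnight | 5.00 | 18.4 | 0.5 |
| midnight | 20.0 | 0 | 0 |

(scatter of a reading: 0.5 percentage points)

- reactions considered so far: starting material + enzyme <-> complex; starting material + protic impurity -> quenched substrate; 2 enzyme -> spent catalyst; complex -> enzyme + target; target -> over-reaction product

- when, up to 25 h, the flask holds most target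
- the amount of target, in percent of the starting material charged, at that time

We compare two constants, treating each step as approximately first-order (pseudo-first-order for starting material): how fast target is fed, and how fast it is spent.

1. Spending. In the summer run c(starting material) is down to 5.7% at 1.00 h, so the target's tail gives k = 0.410 /h.

2. Feeding, way one. The winter run's first reading of starting material, scaled to the flask's enzyme, gives 1.75 /h.

3. Feeding, way two. The summer run, scaled the same way, gives 1.62 /h. The two agree, and both runs share the flask's 41 mM.

4. The midnight run parts from them at 1.05 /h, which is lower. It holds twice the charge, yet its early rate per enzyme is 1.17 times winter's. So this constant cheats for our 41 mM, and we drop it.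

5. We take the mean, 1.68 /h. So ρ = 4.10, the race ratio: feeding constant over spending constant.

6. For two first-order steps in a row, target tops where feeding equals spending. That comes at ln ρ over the difference of the constants, 1.11 h, with share ρ^(−1/(ρ−1)) = 63.4% of what is not quenched.

7. The impurity can take up to 10.0% of the charge. Taking that ceiling off, we expect about 57.1%.

The forecast, later and higher than our reckoning, said 1.15 h and 60%, “between winter and summer as expected”.

The flask gives 58.6% at 1.07 h.

    starting material + enzyme ⇌ complex (K = 40.0 /M, k = 1.70 × 10⁵ /M/s)
    starting material + protic impurity → quenched substrate (k = 0.900 /M/min)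
    2 enzyme → spent catalyst (k = 23000 /M/min)
    complex → enzyme + target (k = 2000 /min)
    target → over-reaction product (k = 0.00700 /min)

In the flask, 92.3% of the charge ends as over-reaction product, and the share from step 6 applied to that gives 58.5%. The neighbouring flask changes one setting, the enzyme, to 0.0019 mM. Scaling the race ratio by the enzyme charge gives ρ = 10.5 there, and the peak share is 78.1%. That neighbour ends with 95.5% as over-reaction product, which makes the reckoned peak 74.6%. The neighbouring flask holds 73.7% at its best.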